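**Remark on the chemistry:** germacrane numbering is used throughout (ring C1–C10, acrylate unit C11–C13 on C7, C14 on C10, C15 on C4). The seco acid 39 and the target 41 agree atom by atom in the configuration at C7 and C8 and in both alkene geometries, so 39 is taken as drawn and used unprotected in the last step. It is assumed that a P450 variant with the required C6 site and face selectivity can be obtained by directed evolution.

## Structural features

The target is a ten-membered carbocycle (C1–C10) fused across C6–C7 to an α-methylene-γ-butyrolactone (O, C6, C7, C11, C12). Both ring alkenes, C1=C10 and C4=C5, are trisubstituted and cis within the ring (E by the sequence rule only because C14 and C15 outrank the ring carbons), so C2/C9 and C3/C6 are cis pairs. C6, C7 and C8 are contiguous stereocentres (6R,7S,8S), with the lactone oxygen, C11 and the isovalerate oxygen all on one face. Fragile groups are the C14 enal, the exocyclic acrylate, the secondary isovalerate, the primary allylic C15 alcohol and the skipped diene; a free C8 hydroxyl would also trap a C12 carbonyl as the 8,12-lactone and a C14 aldehyde as a five-membered lactol. The real difficulty is a medium ring with two geometry-defined trisubstituted alkenes, four oxidation levels to tell apart at C8, C12, C14 and C15, and oxygenation of C6 on the face of C11. The key step exploits that C6–H is allylic to C4=C5 and γ to the C12 carboxyl on C11: one C–H hydroxylation creates C6, and the hydroxy acid closes the lactone ring by itself. Competing C–H bonds are at C2, C3, C9, C15 and the tertiary allylic C7. The two halves C2–C1=C10(C14)–C9 and C6–C5=C4(C15)–C3 share one 2-substituted but-2-ene-1,4-diyl pattern, so both alkenes can come from the same directed trans-hydroalumination/iodination of a propargylic alcohol.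

## Logic of the disconnections

41 ⇒ 39 (through 40). The C6–O and O–C12 bonds are cut. This removes the lactone ring and the C6 stereocentre in one move and leaves a seco acid with only C7 and C8 to build. The forward step must oxidise one allylic C–H among several and on one face, which no small reagent can do here; it is therefore assigned to an enzyme and placed last.

39 ⇒ 38 ⇒ 36 ⇒ 35 ⇒ 33 + 34. The C14 aldehyde and C15 alcohol are masked (dioxolane, silyl ether), C12 is taken back to a protected allylic alcohol, and the C8–O acyl bond is cut. The order is forced: C8 must be acylated before C12 is oxidised, because a free C8 hydroxyl would lactonise onto C12. The acetal must be cyclic to survive the chlorite oxidation, and the C12 ether must come off without acid or base (oxidative cleavage).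

33 ⇒ 32 ⇒ 31 ⇒ 30. The ring bond C2–C3 is cut between two allylic carbons, with a sulfonyl group on C2 and a bromide on C3. The sulfone is put on C2 because the allyl unit C2–C1–C10 has one fully substituted end, so hydride delivery in the later desulfonylation can only go to C2. The gain is an open chain; the demand is high dilution and a substrate free of esters and carbonyls, which dictates the protecting-group pattern of 30.

30 ⇒ 29 ⇒ 28 ⇒ 27 ⇒ 26 + 23. The C11=C13 and C11–C12 bonds are cut back to an amide carbonyl at C11. This is done because the aldol leaves C11 as a carboxyl derivative. The forward steps need a non-basic methylenation (C7 is epimerisable) and an excess of organolithium, since the sulfone α-protons are acidic.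

26 ⇒ 25 ⇒ 24 ⇒ 22 + 10. The C7–C8 bond is cut as a syn aldol; it joins the two halves and sets both stereocentres from one auxiliary. The demand is a β,γ-unsaturated aldehyde (10) that must not slip into conjugation.

10 ⇒ 9 ⇒ 7 + 8; 7 ⇒ 4 + 5; 4 ⇒ 3 ⇒ 2 ⇒ 1. The C9–C10 bond (sp3–sp2 coupling), the C2–S bond, and the H/I pair across C1=C10 are cut in turn. The alkene geometry then rests on a trans-hydroalumination that places iodine cis to C2, and the coupling must proceed with retention.

22 ⇒ 21 ⇒ 19 + 20; 19 ⇒ 16 + 17; 16 ⇒ 14 + 15; 14 ⇒ 13 ⇒ 12 ⇒ 11. The C3–C4 bond (hydroxymethyl coupling), the N–C11 bond, the C6–C7 bond (acetate alkylation) and the H/I pair across C4=C5 are cut. The same alkyne logic as in the other half fixes C3 cis to C6; the pivalate on C3 must survive the aldol and organometallic steps.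

23 ⇒ 20. The benzylic C–O bond is cut; a simple etherification supplies the alkoxymethyl nucleophile for C12.

## Other disconnections considered

Alternative 1: The cut is the C7–C8 bond, with the C11=C13 alkene moved back to C7=C11 and C13 tied to the C8 oxygen, so that the carbocycle is enlarged to a thirteen-membered ring. Forward, tin–lithium exchange with n-BuLi at C8 would trigger a Wittig–Still [2,3]-shift that forms C7–C8, moves the alkene to C11=C13 and contracts the ring to the ten-membered homoallylic alcohol A1.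
- In favour: the ring is first closed as a less strained ether; the shift is concerted and would create C7, C8 and the exocyclic methylene together; the C8 hydroxyl emerges free for direct acylation; the C6 oxygen is already present, so no C–H oxidation is needed.
- Against: a tin-bearing C8 next to oxygen and a defined C7=C11 geometry must be built into a macrocycle; chirality transfer depends on the conformation of a flexible ring; [1,2]-shift and elimination compete under n-BuLi; A1 still needs adjustment at C12, C14 and C15 and lactonisation.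
- Comparison: on structure it carries the C6 oxygen from synthesis, which is the better choice for certainty about the C6 configuration. On mechanism a sigmatropic shift is better understood than an enzyme not yet evolved, but for C7/C8 the auxiliary-controlled aldol of the chosen plan is the better-precedented control element. On step economy the two are about equal, since the extra C6 stereocentre and its protection offset the sulfone steps saved.

Alternative 2: The cut is a transannular C1–C6 bond, so that the ten-membered ring is read as a decalin cleaved across its ring fusion. Forward, an Eschenmoser–Tanabe fragmentation (p-toluenesulfonohydrazide acting on a C10 carbonyl flanked by a C1–C6 epoxide) would break C1–C6, make C1–C10 a triple bond and C6 a ketone, and so deliver the cyclodecenynone A2.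
- In favour: no high-dilution ring closure, which is better than step 22 of the chosen plan; C7 and C8 can be set on a rigid six-membered ring; the C4=C5 geometry is fixed by the bicycle; the C6 ketone can give the lactone oxygen by reduction.
- Against: the C1≡C10 alkyne must be converted regio- and stereoselectively into the trisubstituted enal, and a ring alkyne flanked by two methylenes offers little regiocontrol; the C6 ketone must be reduced on one face of a flexible enone; the acetate side chain still needs α-methylenation; the bicyclic substrate of the fragmentation is itself long to make.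
- Comparison: on structure it is the equal of Alternative 1 in carrying the C6 oxygen. On mechanism the fragmentation is the more reliable ring-forming event. On step economy it is likely worse than the chosen plan because of the alkyne-to-enal problem and the construction of the bicycle, though it avoids an unprecedented last step.

Alternative 3: The cut is the C4=C5 alkene. Forward, an intramolecular Horner–Wadsworth–Emmons reaction (LiCl, amine base) between a phosphonoacetate unit at C4 and an aldehyde group at C5 would close the ring as the enoate A3.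
- In favour: mild conditions tolerate esters and silyl ethers; the intrinsic preference (ester trans to C6) coincides with the ring-cis geometry needed; C15 arrives differentiated as an ester; all three stereocentres are in place beforehand.
- Against: olefination closure of a ten-membered carbocycle has to beat strain and dimerisation; the aldehyde carbon C5 stands next to the silyloxy-bearing C6 (epimerisation, β-elimination); the C15 ester must later be reduced by hydride in the presence of other groups; four silyl and benzyl ethers must be told apart.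
- Comparison: on structure it needs the C6 stereocentre and its protection from the start, whereas the chosen plan defers C6 to the end. On mechanism it is the equal of the sulfone alkylation in medium-ring precedent and the better in functional-group tolerance. On step economy it is about equal, and it is the better plan if no suitable enzyme can be evolved.

Key step: step 29

## Route

Step 1
Reactants: 1 3,3-diethoxyprop-1-yne
Product: 2 2-ethynyl-1,3-dioxolane
Conditions: HOCH2CH2OH, TsOH (cat.), 80 °C, EtOH distilled off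
Reagents that add atoms: ethane-1,2-diol, OCCO
Why: Acid-catalysed transacetalisation, driven by removal of ethanol and the entropy gain of the cyclic acetal. The dioxolane is chosen because an open-chain enal acetal would not survive the chlorite oxidation of step 27.

Step 2
Reactants: 2 2-ethynyl-1,3-dioxolane
Product: 3 3-(1,3-dioxolan-2-yl)prop-2-yn-1-ol
Conditions: n-BuLi, THF, −78 °C; (CH2O)n, −78 °C → rt
Reagents that add atoms: formaldehyde (as paraformaldehyde), C=O
Why: Addition of a lithium acetylide to formaldehyde (alkynylation); the acetal is inert to base and no stereocentre is formed.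

Step 3
Reactants: 3 3-(1,3-dioxolan-2-yl)prop-2-yn-1-ol
Product: 4 (2Z)-3-(1,3-dioxolan-2-yl)-3-iodoprop-2-en-1-ol
Conditions: NaAlH2(OCH2CH2OMe)2, THF, 0 °C; then I2, −78 °C
Reagents that add atoms: iodine, [I][I]
Why: Hydroxyl-directed trans-hydroalumination of a propargylic alcohol puts hydride on C1 and aluminium on C10 within a five-membered alkoxyaluminate. Iodinolysis with retention gives the Z-iodoalkene, which fixes C2 cis to the future C9.

Step 4
Reactants: 4 (2Z)-3-(1,3-dioxolan-2-yl)-3-iodoprop-2-en-1-ol; 5 sodium benzenesulfinate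
Product: 7 2-[(1Z)-1-iodo-3-(phenylsulfonyl)prop-1-en-1-yl]-1,3-dioxolane, via allylic mesylate 6 (not isolated)
Conditions: MsCl, Et3N, CH2Cl2, −20 °C; then PhSO2Na, DMF, rt
Reagents that add atoms: sodium benzenesulfinate 5, [Na+].[O-]S(=O)c1ccccc1
Why: Mesylation followed by S-alkylation of the sulfinate (SN2 at the primary allylic carbon); SN2' is blocked by the fully substituted iodo-carbon and the base-stable acetal is untouched.

Step 5
Reactants: 7 2-[(1Z)-1-iodo-3-(phenylsulfonyl)prop-1-en-1-yl]-1,3-dioxolane; 8 ethyl bromoacetate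
Product: 9 ethyl (3E)-3-(1,3-dioxolan-2-yl)-5-(phenylsulfonyl)pent-3-enoate
Conditions: BrZnCH2CO2Et (from 8, Zn, THF), Pd(dba)2 (5 mol %), P(t-Bu)3 (5 mol %), THF, rt
Reagents that add atoms: ethyl bromoacetate 8 (as its zinc reagent), BrCC(=O)OCC
Why: Negishi-type cross-coupling of a Reformatsky zinc enolate with an alkenyl iodide; retention at sp2 carbon places C9 cis to C2. The weakly basic zinc reagent leaves the sulfone α-protons alone.

Step 6
Reactants: 9 ethyl (3E)-3-(1,3-dioxolan-2-yl)-5-(phenylsulfonyl)pent-3-enoate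
Product: 10 (3E)-3-(1,3-dioxolan-2-yl)-5-(phenylsulfonyl)pent-3-enal
Conditions: i-Bu2AlH (1.1 equiv), CH2Cl2, −78 °C; MeOH, aq. KNaC4H4O6 (potassium sodium tartrate)
Reagents that add atoms: none
Why: Partial reduction of an ester through the aluminium hemiacetal that is stable at −78 °C. The β,γ-unsaturated aldehyde is used at once and cold so that the alkene does not move into conjugation.

Step 7
Reactants: 11 but-2-yne-1,4-diol
Product: 12 4-[(tert-butyldiphenylsilyl)oxy]but-2-yn-1-ol
Conditions: t-BuPh2SiCl (1 equiv), imidazole, THF, 0 °C → rt, diol in threefold excess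
Reagents that add atoms: tert-butyl(chloro)diphenylsilane, CC(C)(C)[Si](Cl)(c1ccccc1)c1ccccc1
Why: Statistical monosilylation of a symmetrical diol used in excess; the robust silyl ether will carry C15–O to the penultimate step.

Step 8
Reactants: 12 4-[(tert-butyldiphenylsilyl)oxy]but-2-yn-1-ol
Product: 13 (2Z)-4-[(tert-butyldiphenylsilyl)oxy]-3-iodobut-2-en-1-ol
Conditions: NaAlH2(OCH2CH2OMe)2, THF, 0 °C; then I2, −78 °C
Reagents that add atoms: iodine, [I][I]
Why: Same hydroxyl-directed trans-hydroalumination/iodination as step 3 (hydride to C5, aluminium then iodine to C4), so iodine and later C3 stand cis to C6.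

Step 9
Reactants: 13 (2Z)-4-[(tert-butyldiphenylsilyl)oxy]-3-iodobut-2-en-1-ol
Product: 14 {[(2Z)-4-bromo-2-iodobut-2-en-1-yl]oxy}(tert-butyl)diphenylsilane
Conditions: CBr4, PPh3, CH2Cl2, 0 °C
Reagents that add atoms: tetrabromomethane, BrC(Br)(Br)Br
Why: Appel bromination of a primary allylic alcohol under neutral conditions; the alkene geometry and the silyl ether are unaffected.

Step 10
Reactants: 14 {[(2Z)-4-bromo-2-iodobut-2-en-1-yl]oxy}(tert-butyl)diphenylsilane; 15 acetic acid
Product: 16 (4Z)-6-[(tert-butyldiphenylsilyl)oxy]-5-iodohex-4-enoic acid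
Conditions: AcOH, LiN(i-Pr)2 (2 equiv per AcOH), THF/DMPU, 0 → 40 °C; then 14, −20 °C → rt; aq. HCl
Reagents that add atoms: acetic acid 15, CC(=O)O
Why: C-alkylation of the acetic acid dianion (enediolate) with a reactive allylic bromide forms the C6–C7 bond by SN2. The amide base is fully consumed before the bromide is added, to spare the alkenyl iodide.

Step 11
Reactants: 16 (4Z)-6-[(tert-butyldiphenylsilyl)oxy]-5-iodohex-4-enoic acid; 17 (4R)-4-benzyl-1,3-oxazolidin-2-one
Product: 19 (4R)-4-benzyl-3-{(4Z)-6-[(tert-butyldiphenylsilyl)oxy]-5-iodohex-4-enoyl}-1,3-oxazolidin-2-one, via mixed pivalic anhydride 18 (not isolated)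
Conditions: t-BuCOCl, Et3N, THF, −20 °C; then 17, LiCl, rt
Reagents that add atoms: (4R)-4-benzyl-1,3-oxazolidin-2-one 17, O=C1N[C@H](Cc2ccccc2)CO1
Why: N-acylation of the oxazolidinone through the mixed anhydride; the hindered pivaloyl carbonyl directs attack to the desired acyl group.

Step 12
Reactants: 19 (4R)-4-benzyl-3-{(4Z)-6-[(tert-butyldiphenylsilyl)oxy]-5-iodohex-4-enoyl}-1,3-oxazolidin-2-one; 20 (tributylstannyl)methanol
Product: 21 (4R)-4-benzyl-3-{(4E)-6-[(tert-butyldiphenylsilyl)oxy]-5-(hydroxymethyl)hex-4-enoyl}-1,3-oxazolidin-2-one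
Conditions: Pd(PPh3)4 (5 mol %), 1,4-dioxane, 85 °C
Reagents that add atoms: (tributylstannyl)methanol 20, CCCC[Sn](CCCC)(CCCC)CO
Why: Stille (Kosugi–Migita) hydroxymethylation of an alkenyl iodide; retention at C4 places the new C3 cis to C6 and the C15 arm trans to it.

Step 13
Reactants: 21 (4R)-4-benzyl-3-{(4E)-6-[(tert-butyldiphenylsilyl)oxy]-5-(hydroxymethyl)hex-4-enoyl}-1,3-oxazolidin-2-one
Product: 22 (4R)-4-benzyl-3-{(4E)-6-[(tert-butyldiphenylsilyl)oxy]-5-[(pivaloyloxy)methyl]hex-4-enoyl}-1,3-oxazolidin-2-one
Conditions: t-BuCOCl, pyridine, DMAP (cat.), CH2Cl2, 0 °C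
Reagents that add atoms: pivaloyl chloride, CC(C)(C)C(=O)Cl
Why: Acylation of the primary allylic alcohol. The pivalate survives the aldol, aluminium amide and organometallic steps and is later removed by hydride when no other carbonyl is left.

Step 14
Reactants: 20 (tributylstannyl)methanol
Product: 23 tributyl{[(4-methoxybenzyl)oxy]methyl}stannane
Conditions: NaH, THF/DMF, 0 °C; 4-MeOC6H4CH2Cl, Bu4NI (cat.), rt
Reagents that add atoms: 4-methoxybenzyl chloride, COc1ccc(CCl)cc1
Why: Williamson etherification; it provides the precursor of the alkoxymethyllithium that will deliver C12 with an oxidatively removable ether.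

Step 15
Reactants: 22 (4R)-4-benzyl-3-{(4E)-6-[(tert-butyldiphenylsilyl)oxy]-5-[(pivaloyloxy)methyl]hex-4-enoyl}-1,3-oxazolidin-2-one; 10 (3E)-3-(1,3-dioxolan-2-yl)-5-(phenylsulfonyl)pent-3-enal
Product: 24 (4R)-4-benzyl-3-{(2R,3S,5E)-2-[(2E)-4-[(tert-butyldiphenylsilyl)oxy]-3-[(pivaloyloxy)methyl]but-2-en-1-yl]-5-(1,3-dioxolan-2-yl)-3-hydroxy-7-(phenylsulfonyl)hept-5-enoyl}-1,3-oxazolidin-2-one
Conditions: Bu2BOTf, i-Pr2NEt, CH2Cl2, 0 °C; 10, −78 → 0 °C; then pH 7 buffer (Na2HPO4/NaH2PO4), MeOH, H2O2, 0 °C
Reagents that add atoms: none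
Why: Evans syn aldol. The Z-boron enolate reacts through a chair transition state with the aldehyde on the enolate face away from the benzyl group of the (R)-auxiliary, which sets C7 (R here) and C8 (S) as the (2R,3S) syn pair. Enolisation is completed before the labile aldehyde is added at −78 °C.

Step 16
Reactants: 24 aldol adduct (as named in step 15)
Product: 25 (2R,3S,5E)-2-[(2E)-4-[(tert-butyldiphenylsilyl)oxy]-3-[(pivaloyloxy)methyl]but-2-en-1-yl]-5-(1,3-dioxolan-2-yl)-3-hydroxy-N-methoxy-N-methyl-7-(phenylsulfonyl)hept-5-enamide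
Conditions: MeNHOMe·HCl, AlMe3, CH2Cl2, −10 → 0 °C
Reagents that add atoms: N,O-dimethylhydroxylamine hydrochloride, CNOC.Cl
Why: Transamination of the imide by the aluminium amide, assisted by the free β-hydroxyl; the auxiliary is released intact, and the hindered pivalate and the dioxolane are inert at 0 °C.

Step 17
Reactants: 25 N-methoxy-N-methylamide (as named in step 16)
Product: 26 (2R,3S,5E)-2-[(2E)-4-[(tert-butyldiphenylsilyl)oxy]-3-[(pivaloyloxy)methyl]but-2-en-1-yl]-5-(1,3-dioxolan-2-yl)-N-methoxy-N-methyl-7-(phenylsulfonyl)-3-[(triethylsilyl)oxy]hept-5-enamide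
Conditions: Et3SiCl, imidazole, DMAP (cat.), DMF, rt
Reagents that add atoms: chlorotriethylsilane, CC[Si](Cl)(CC)CC
Why: Silylation under basic conditions. A silyl triflate is avoided because Lewis acid could open the dioxolane onto the neighbouring C8 hydroxyl.

Step 18
Reactants: 26 silyl ether (as named in step 17); 23 tributyl{[(4-methoxybenzyl)oxy]methyl}stannane
Product: 27 (3R,4S,6E)-3-[(2E)-4-[(tert-butyldiphenylsilyl)oxy]-3-[(pivaloyloxy)methyl]but-2-en-1-yl]-6-(1,3-dioxolan-2-yl)-1-[(4-methoxybenzyl)oxy]-8-(phenylsulfonyl)-4-[(triethylsilyl)oxy]oct-6-en-2-one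
Conditions: 23, n-BuLi, THF, −78 °C (2.5 equiv of the lithium reagent); then 26 added, −78 °C; AcOH, −78 °C
Reagents that add atoms: tributyl{[(4-methoxybenzyl)oxy]methyl}stannane 23 (as the alkoxymethyllithium), CCCC[Sn](CCCC)(CCCC)COCc1ccc(OC)cc1
Why: Tin–lithium exchange gives the alkoxymethyllithium, which adds to the N-methoxy-N-methylamide to form a stable chelated adduct that releases the ketone only on quench. One equivalent is consumed by the acidic sulfone α-proton and returned on quench. Adding the substrate to excess reagent at −78 °C keeps addition to C11 faster than any reaction of the sulfonyl carbanion.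

Step 19
Reactants: 27 ketone (as named in step 18)
Product: 28 (7S,8S)-2,3-seco-germacra-1(10),4,11(13)-triene with C2 phenylsulfonyl, C3 pivaloyloxy, C8 triethylsilyloxy, C12 (4-methoxybenzyl)oxy, C14 as 1,3-dioxolan-2-yl and C15 tert-butyldiphenylsilyloxy; C3 cis to C6 and C2 cis to C9
Conditions: Cp2Ti(μ-CH2)(μ-Cl)AlMe2, pyridine (cat.), THF/toluene, −40 → 0 °C
Reagents that add atoms: Tebbe reagent Cp2Ti(μ-CH2)(μ-Cl)AlMe2 (Cl→Al bridge bond not drawn), C[Al](C)C[Ti](Cl)(C1C=CC=C1)C1C=CC=C1
Why: Tebbe methylenation of the ketone. The reagent is not basic, so C7 is not epimerised, the β-silyloxy group is not eliminated and the sulfone is not deprotonated; the ketone reacts much faster than the hindered pivalate.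

Step 20
Reactants: 28 pivalate (as described in step 19)
Product: 29 the C3 alcohol corresponding to 28 (C3–OH, otherwise unchanged)
Conditions: i-Bu2AlH (2.5 equiv), CH2Cl2, −78 °C
Reagents that add atoms: none
Why: Reductive cleavage of the pivalate, now the only carbonyl group in the molecule; at −78 °C the dioxolane, the ethers and the sulfone are not touched.

Step 21
Reactants: 29 C3 alcohol (as described in step 20)
Product: 30 the C3 bromide corresponding to 29 (C3–Br, otherwise unchanged)
Conditions: CBr4, PPh3, 2,6-lutidine, CH2Cl2, −20 °C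
Reagents that add atoms: tetrabromomethane, BrC(Br)(Br)Br
Why: Appel bromination of the primary allylic alcohol, buffered so that the triethylsilyl ether and the dioxolane survive.

Step 22
Reactants: 30 C3 bromide (as described in step 21)
Product: 31 (7S,8S)-2-(phenylsulfonyl)germacra-1(10)E,4E,11(13)-triene with C8 triethylsilyloxy, C12 (4-methoxybenzyl)oxy, C14 as 1,3-dioxolan-2-yl and C15 tert-butyldiphenylsilyloxy; both ring alkenes ring-cis; mixture of C2 epimers
Conditions: LiN(SiMe3)2 (1.2 equiv), THF, −78 → −20 °C, slow addition of 30 (final 2 mM)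
Reagents that add atoms: none
Why: Intramolecular alkylation of the lithiated allylic sulfone (α-attack, SN2 at the primary allylic bromide) closes the ten-membered ring under high dilution. Both alkene geometries are already fixed, and the C2 configuration is irrelevant because the sulfonyl group is removed next.

Step 23
Reactants: 31 macrocyclic sulfone (as described in step 22)
Product: 32 (7S,8S)-germacra-1(10)E,4E,11(13)-triene with C8 triethylsilyloxy, C12 (4-methoxybenzyl)oxy, C14 as 1,3-dioxolan-2-yl and C15 tert-butyldiphenylsilyloxy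
Conditions: PdCl2(dppp) (10 mol %), LiBHEt3, THF, 0 °C → rt
Reagents that add atoms: none
Why: Palladium-catalysed reductive desulfonylation. Zerovalent palladium ionises the allylic sulfone to a π-allyl complex over C2–C1–C10, and hydride attacks the less substituted terminus C2. Because C10 is fully substituted, the alkene stays at C1=C10 with its geometry.

Step 24
Reactants: 32 macrocycle (as described in step 23)
Product: 33 the C8 alcohol corresponding to 32 (C8–OH, otherwise unchanged)
Conditions: HF·pyridine, pyridine, THF, 0 °C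
Reagents that add atoms: none
Why: Fluoride-mediated cleavage selective for the triethylsilyl ether over the tert-butyldiphenylsilyl ether. The pyridine buffer keeps the medium too weakly acidic for the freed C8 hydroxyl to transacetalise with the C14 dioxolane.

Step 25
Reactants: 33 C8 alcohol (as described in step 24); 34 isovaleric anhydride
Product: 35 the C8 3-methylbutanoate of 33
Conditions: 34, DMAP, Et3N, CH2Cl2, rt
Reagents that add atoms: isovaleric anhydride 34, CC(C)CC(=O)OC(=O)CC(C)C
Why: DMAP-catalysed acylation of the hindered secondary alcohol with retention at C8. It is done before C12 is oxidised so that no hydroxy acid able to form the 8,12-lactone ever exists.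

Step 26
Reactants: 35 isovalerate (as described in step 25)
Product: 36 the C12 alcohol corresponding to 35 (C12–OH, otherwise unchanged)
Conditions: DDQ, CH2Cl2/pH 7 buffer (Na2HPO4/NaH2PO4), 0 °C
Reagents that add atoms: none
Why: Oxidative cleavage of the 4-methoxybenzyl ether (hydride abstraction, then hydrolysis of the oxocarbenium ion) under neutral conditions that spare the ester, the silyl ether and the dioxolane.

Step 27
Reactants: 36 C12 alcohol (as described in step 26)
Product: 38 (7S,8S)-15-[(tert-butyldiphenylsilyl)oxy]-14,14-(ethylenedioxy)-8-(3-methylbutanoyloxy)germacra-1(10)E,4E,11(13)-trien-12-oic acid, via C12 aldehyde 37 (not isolated)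
Conditions: DMP, NaHCO3, CH2Cl2, 0 °C; then NaClO2, NaH2PO4, 2-methylbut-2-ene, t-BuOH/H2O, 0 °C
Reagents that add atoms: sodium chlorite, [Na+].[O-]Cl=O
Why: Oxidation of the allylic alcohol to the 2-substituted acrolein, then Pinnick oxidation to the acrylic acid, with 2-methylbut-2-ene trapping hypochlorous acid. The cyclic acetal and the silyl ether tolerate the NaH2PO4 buffer at 0 °C, so C14 is not exposed to the oxidant.

Step 28
Reactants: 38 protected acid (as named in step 27)
Product: 39 (7S,8S)-15-hydroxy-8-(3-methylbutanoyloxy)-14-oxogermacra-1(10)E,4E,11(13)-trien-12-oic acid (6-deoxy seco acid; both ring alkenes ring-cis)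
Conditions: 48% aq. HF, MeCN, 0 °C → rt
Reagents that add atoms: water, O
Why: Acid hydrolysis of the dioxolane to the enal and fluoride-assisted desilylation take place in one medium. The isovalerate, the acrylic acid and the alkenes are stable to it, and no lactone can form because C8 is acylated.

Step 29
Reactants: 39 6-deoxy seco acid (as named in step 28)
Product: 41 (6R,7S,8S)-15-hydroxy-8-(3-methylbutanoyloxy)-14-oxogermacra-1(10)E,4E,11(13)-trien-12,6-olide (CNP0345200.6), via 6-hydroxy seco acid 40 (not isolated)
Conditions: engineered CYP71-family P450 with its NADPH–P450 reductase (cell lysate), NADP+ (cat.), D-glucose, glucose dehydrogenase, air, K2HPO4/KH2PO4 buffer pH 7.5, 25 °C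
Reagents that add atoms: dioxygen, O=O
Why: Proposed new method: the oxoiron porphyrin radical cation of the P450 (formally tetravalent iron) abstracts the C6 hydrogen that lies cis to C11, the allylic C6 radical recombines with the iron-bound hydroxyl (oxygen rebound) to give 40, and the C6 hydroxyl then attacks the C12 carboxyl in a 5-exo-trig acyl substitution with loss of water, closing the cis-fused γ-lactone of 41. The closest known reaction type is the CYP71-family C6 hydroxylation of germacra-1(10),4,11(13)-trien-12-oic acids followed by spontaneous lactonisation; new here are the cis,cis ring, the opposite C6 face and the additional C8 ester, C14 aldehyde and C15 alcohol. The new stereocentre C6 is controlled by the enzyme pocket alone, and rebound with retention puts oxygen on the face of the hydrogen removed. The selectivity needed is C6 over C2, C3, C9, C15 and the tertiary allylic C7–H, and over epoxidation of three alkenes and oxidation of the enal. The C12 carboxylate serves as anchor and places the C6–H bond (γ to it and allylic) over the iron; variants are to be selected by directed evolution. Lactonisation should be spontaneous because hydroxyl and acrylic acid sit cis on adjacent ring carbons, and a work-up at pH 4 would complete it if needed. Lysate with a glucose/glucose dehydrogenase NADPH cycle is used instead of whole cells to keep host reductases away from the enal.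

## Compound list

1 | 3,3-diethoxyprop-1-yne | C#CC(OCC)OCC | starting material
2 | 2-ethynyl-1,3-dioxolane | C#CC1OCCO1 | intermediate
3 | 3-(1,3-dioxolan-2-yl)prop-2-yn-1-ol | OCC#CC1OCCO1 | intermediate
4 | (2Z)-3-(1,3-dioxolan-2-yl)-3-iodoprop-2-en-1-ol | OC/C=C(\I)C1OCCO1 | intermediate
5 | sodium benzenesulfinate | [Na+].[O-]S(=O)c1ccccc1 | starting material
6 | (2Z)-3-(1,3-dioxolan-2-yl)-3-iodoprop-2-en-1-yl methanesulfonate | CS(=O)(=O)OC/C=C(\I)C1OCCO1 | intermediate
7 | 2-[(1Z)-1-iodo-3-(phenylsulfonyl)prop-1-en-1-yl]-1,3-dioxolane | O=S(=O)(C/C=C(\I)C1OCCO1)c1ccccc1 | intermediate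
8 | ethyl bromoacetate | BrCC(=O)OCC | starting material
9 | ethyl (3E)-3-(1,3-dioxolan-2-yl)-5-(phenylsulfonyl)pent-3-enoate | CCOC(=O)C/C(=C\CS(=O)(=O)c1ccccc1)C1OCCO1 | intermediate
10 | (3E)-3-(1,3-dioxolan-2-yl)-5-(phenylsulfonyl)pent-3-enal | O=CC/C(=C\CS(=O)(=O)c1ccccc1)C1OCCO1 | intermediate
11 | but-2-yne-1,4-diol | OCC#CCO | starting material
12 | 4-[(tert-butyldiphenylsilyl)oxy]but-2-yn-1-ol | OCC#CCO[Si](c1ccccc1)(c1ccccc1)C(C)(C)C | intermediate
13 | (2Z)-4-[(tert-butyldiphenylsilyl)oxy]-3-iodobut-2-en-1-ol | OC/C=C(\I)CO[Si](c1ccccc1)(c1ccccc1)C(C)(C)C | intermediate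
14 | {[(2Z)-4-bromo-2-iodobut-2-en-1-yl]oxy}(tert-butyl)diphenylsilane | BrC/C=C(\I)CO[Si](c1ccccc1)(c1ccccc1)C(C)(C)C | intermediate
15 | acetic acid | CC(=O)O | starting material
16 | (4Z)-6-[(tert-butyldiphenylsilyl)oxy]-5-iodohex-4-enoic acid | OC(=O)CC/C=C(\I)CO[Si](c1ccccc1)(c1ccccc1)C(C)(C)C | intermediate
17 | (4R)-4-benzyl-1,3-oxazolidin-2-one | O=C1N[C@H](Cc2ccccc2)CO1 | starting material
18 | (4Z)-6-[(tert-butyldiphenylsilyl)oxy]-5-iodohex-4-enoic pivalic anhydride | CC(C)(C)C(=O)OC(=O)CC/C=C(\I)CO[Si](c1ccccc1)(c1ccccc1)C(C)(C)C | intermediate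
19 | (4R)-4-benzyl-3-{(4Z)-6-[(tert-butyldiphenylsilyl)oxy]-5-iodohex-4-enoyl}-1,3-oxazolidin-2-one | O=C1OC[C@@H](Cc2ccccc2)N1C(=O)CC/C=C(\I)CO[Si](c1ccccc1)(c1ccccc1)C(C)(C)C | intermediate
20 | (tributylstannyl)methanol | CCCC[Sn](CCCC)(CCCC)CO | starting material
21 | (4R)-4-benzyl-3-{(4E)-6-[(tert-butyldiphenylsilyl)oxy]-5-(hydroxymethyl)hex-4-enoyl}-1,3-oxazolidin-2-one (hydroxymethyl cis to C6) | O=C1OC[C@@H](Cc2ccccc2)N1C(=O)CC/C=C(\CO)CO[Si](c1ccccc1)(c1ccccc1)C(C)(C)C | intermediate
22 | (4R)-4-benzyl-3-{(4E)-6-[(tert-butyldiphenylsilyl)oxy]-5-[(pivaloyloxy)methyl]hex-4-enoyl}-1,3-oxazolidin-2-one (pivaloyloxymethyl cis to C6) | O=C1OC[C@@H](Cc2ccccc2)N1C(=O)CC/C=C(\COC(=O)C(C)(C)C)CO[Si](c1ccccc1)(c1ccccc1)C(C)(C)C | intermediate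
23 | tributyl{[(4-methoxybenzyl)oxy]methyl}stannane | CCCC[Sn](CCCC)(CCCC)COCc1ccc(OC)cc1 | intermediate
24 | (4R)-4-benzyl-3-{(2R,3S,5E)-2-[(2E)-4-[(tert-butyldiphenylsilyl)oxy]-3-[(pivaloyloxy)methyl]but-2-en-1-yl]-5-(1,3-dioxolan-2-yl)-3-hydroxy-7-(phenylsulfonyl)hept-5-enoyl}-1,3-oxazolidin-2-one | O=C1OC[C@@H](Cc2ccccc2)N1C(=O)[C@@H]([C@@H](O)C/C(=C\CS(=O)(=O)c2ccccc2)C2OCCO2)C/C=C(\COC(=O)C(C)(C)C)CO[Si](c2ccccc2)(c2ccccc2)C(C)(C)C | intermediate
25 | (2R,3S,5E)-2-[(2E)-4-[(tert-butyldiphenylsilyl)oxy]-3-[(pivaloyloxy)methyl]but-2-en-1-yl]-5-(1,3-dioxolan-2-yl)-3-hydroxy-N-methoxy-N-methyl-7-(phenylsulfonyl)hept-5-enamide | CON(C)C(=O)[C@@H]([C@@H](O)C/C(=C\CS(=O)(=O)c1ccccc1)C1OCCO1)C/C=C(\COC(=O)C(C)(C)C)CO[Si](c1ccccc1)(c1ccccc1)C(C)(C)C | intermediate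
26 | (2R,3S,5E)-2-[(2E)-4-[(tert-butyldiphenylsilyl)oxy]-3-[(pivaloyloxy)methyl]but-2-en-1-yl]-5-(1,3-dioxolan-2-yl)-N-methoxy-N-methyl-7-(phenylsulfonyl)-3-[(triethylsilyl)oxy]hept-5-enamide | CON(C)C(=O)[C@@H]([C@@H](O[Si](CC)(CC)CC)C/C(=C\CS(=O)(=O)c1ccccc1)C1OCCO1)C/C=C(\COC(=O)C(C)(C)C)CO[Si](c1ccccc1)(c1ccccc1)C(C)(C)C | intermediate
27 | (3R,4S,6E)-3-[(2E)-4-[(tert-butyldiphenylsilyl)oxy]-3-[(pivaloyloxy)methyl]but-2-en-1-yl]-6-(1,3-dioxolan-2-yl)-1-[(4-methoxybenzyl)oxy]-8-(phenylsulfonyl)-4-[(triethylsilyl)oxy]oct-6-en-2-one | COc1ccc(COCC(=O)[C@@H]([C@@H](O[Si](CC)(CC)CC)C/C(=C\CS(=O)(=O)c2ccccc2)C2OCCO2)C/C=C(\COC(=O)C(C)(C)C)CO[Si](c2ccccc2)(c2ccccc2)C(C)(C)C)cc1 | intermediate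
28 | (7S,8S)-2,3-seco-germacra-1(10),4,11(13)-triene: C2 phenylsulfonyl, C3 pivaloyloxy, C8 triethylsilyloxy, C12 (4-methoxybenzyl)oxy, C14 as 1,3-dioxolan-2-yl, C15 tert-butyldiphenylsilyloxy; C3 cis to C6, C2 cis to C9 | C=C(COCc1ccc(OC)cc1)[C@@H]([C@@H](O[Si](CC)(CC)CC)C/C(=C\CS(=O)(=O)c1ccccc1)C1OCCO1)C/C=C(\COC(=O)C(C)(C)C)CO[Si](c1ccccc1)(c1ccccc1)C(C)(C)C | intermediate
29 | C3 alcohol of the 2,3-seco series (as 28 with C3–OH) | C=C(COCc1ccc(OC)cc1)[C@@H]([C@@H](O[Si](CC)(CC)CC)C/C(=C\CS(=O)(=O)c1ccccc1)C1OCCO1)C/C=C(\CO)CO[Si](c1ccccc1)(c1ccccc1)C(C)(C)C | intermediate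
30 | C3 bromide of the 2,3-seco series (as 28 with C3–Br) | C=C(COCc1ccc(OC)cc1)[C@@H]([C@@H](O[Si](CC)(CC)CC)C/C(=C\CS(=O)(=O)c1ccccc1)C1OCCO1)C/C=C(\CBr)CO[Si](c1ccccc1)(c1ccccc1)C(C)(C)C | intermediate
31 | (7S,8S)-2-(phenylsulfonyl)germacra-1(10)E,4E,11(13)-triene: C8 triethylsilyloxy, C12 (4-methoxybenzyl)oxy, C14 as 1,3-dioxolan-2-yl, C15 tert-butyldiphenylsilyloxy; ring-cis alkenes; C2 epimers | C=C(COCc2ccc(OC)cc2)[C@@H]1C/C=C(/CO[Si](c2ccccc2)(c2ccccc2)C(C)(C)C)CC(S(=O)(=O)c2ccccc2)/C=C(/C2OCCO2)C[C@@H]1O[Si](CC)(CC)CC | intermediate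
32 | (7S,8S)-germacra-1(10)E,4E,11(13)-triene: C8 triethylsilyloxy, C12 (4-methoxybenzyl)oxy, C14 as 1,3-dioxolan-2-yl, C15 tert-butyldiphenylsilyloxy | C=C(COCc2ccc(OC)cc2)[C@@H]1C/C=C(/CO[Si](c2ccccc2)(c2ccccc2)C(C)(C)C)CC/C=C(/C2OCCO2)C[C@@H]1O[Si](CC)(CC)CC | intermediate
33 | (7S,8S)-germacra-1(10)E,4E,11(13)-trien-8-ol: C12 (4-methoxybenzyl)oxy, C14 as 1,3-dioxolan-2-yl, C15 tert-butyldiphenylsilyloxy | C=C(COCc2ccc(OC)cc2)[C@@H]1C/C=C(/CO[Si](c2ccccc2)(c2ccccc2)C(C)(C)C)CC/C=C(/C2OCCO2)C[C@@H]1O | intermediate
34 | isovaleric anhydride (3-methylbutanoic anhydride) | CC(C)CC(=O)OC(=O)CC(C)C | starting material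
35 | 8-O-(3-methylbutanoyl) derivative of 33 | C=C(COCc2ccc(OC)cc2)[C@@H]1C/C=C(/CO[Si](c2ccccc2)(c2ccccc2)C(C)(C)C)CC/C=C(/C2OCCO2)C[C@@H]1OC(=O)CC(C)C | intermediate
36 | (7S,8S)-8-(3-methylbutanoyloxy)germacra-1(10)E,4E,11(13)-trien-12-ol: C14 as 1,3-dioxolan-2-yl, C15 tert-butyldiphenylsilyloxy | C=C(CO)[C@@H]1C/C=C(/CO[Si](c2ccccc2)(c2ccccc2)C(C)(C)C)CC/C=C(/C2OCCO2)C[C@@H]1OC(=O)CC(C)C | intermediate
37 | the corresponding germacra-1(10)E,4E,11(13)-trien-12-al | C=C(C=O)[C@@H]1C/C=C(/CO[Si](c2ccccc2)(c2ccccc2)C(C)(C)C)CC/C=C(/C2OCCO2)C[C@@H]1OC(=O)CC(C)C | intermediate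
38 | (7S,8S)-15-[(tert-butyldiphenylsilyl)oxy]-14,14-(ethylenedioxy)-8-(3-methylbutanoyloxy)germacra-1(10)E,4E,11(13)-trien-12-oic acid | C=C(C(=O)O)[C@@H]1C/C=C(/CO[Si](c2ccccc2)(c2ccccc2)C(C)(C)C)CC/C=C(/C2OCCO2)C[C@@H]1OC(=O)CC(C)C | intermediate
39 | (7S,8S)-15-hydroxy-8-(3-methylbutanoyloxy)-14-oxogermacra-1(10)E,4E,11(13)-trien-12-oic acid (6-deoxy seco acid) | C=C(C(=O)O)[C@@H]1C/C=C(/CO)CC/C=C(/C=O)C[C@@H]1OC(=O)CC(C)C | intermediate
40 | (6R,7R,8S)-6,15-dihydroxy-8-(3-methylbutanoyloxy)-14-oxogermacra-1(10)E,4E,11(13)-trien-12-oic acid (6-OH cis to C11) | C=C(C(=O)O)[C@@H]1[C@H](O)/C=C(/CO)CC/C=C(/C=O)C[C@@H]1OC(=O)CC(C)C | intermediate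
41 | (6R,7S,8S)-15-hydroxy-8-(3-methylbutanoyloxy)-14-oxogermacra-1(10)E,4E,11(13)-trien-12,6-olide (CNP0345200.6) | C=C1C(=O)O[C@@H]2/C=C(/CO)CC/C=C(/C=O)C[C@H](OC(=O)CC(C)C)[C@H]12 | target

## Step count and least certain steps

Total step count: 29. Longest linear sequence: 22 steps (steps 7–13, then 15–29); the other branch (steps 1–6, then 15–29) has 21.

**Step 29 (new method).** The most likely failure is oxidation at the wrong place or face: hydrogen abstraction at C7, C15, C2, C3 or C9, epoxidation of an alkene, or no productive binding of the cis,cis substrate. The pocket of the known enzymes is shaped for the trans,trans acids and the other C6 face. The fallback with known chemistry sets out from 36 and comes back at 41. NOCl/pyridine would convert the C12 hydroxyl into the allylic nitrite F1. Photolysis (Barton nitrite reaction) would give the C12 alkoxy radical, which takes the C6 hydrogen through a six-membered transition state; recombination with NO and tautomerisation would give the 6-oxime F2. Deoximation (aq. NaHSO3 or TiCl3/NH4OAc) would give the conjugated 6-ketone F3. A Corey–Bakshi–Shibata reduction with catecholborane at −78 °C, the catalyst enantiomer being chosen for the 6R alcohol (hydroxyl cis to C11), would give the 6,12-diol F4. TEMPO/PhI(OAc)2 would oxidise the primary allylic alcohol to the aldehyde, whose lactol with the C6 hydroxyl is oxidised on to the silyl- and acetal-protected lactone F5. 48% aq. HF in MeCN, as in step 28, would then give 41. The weak points of this detour are hydrogen transfer from C8 instead of C6 and capture of NO at C4 of the allylic radical.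

**Step 22.** The most likely failure is intermolecular alkylation (oligomers) outrunning the slow ten-membered ring closure, or loss of the dioxolane oxygen by 1,4-elimination from the sulfonyl carbanion. The fallback sets out from 29 and comes back at 31. ClCO2Me/pyridine would give the allylic methyl carbonate F6. LiN(SiMe3)2 (2 equiv) and ClCO2Me at −78 °C would give the α-sulfonyl ester F7. Pd(PPh3)4 in THF at 65 °C under high dilution (Tsuji–Trost macrocyclisation; the methoxide released from the carbonate deprotonates the doubly stabilised carbon, which attacks the less hindered allyl terminus C3) would give the macrocyclic sulfonyl ester F8. Krapcho demethoxycarbonylation (LiCl, wet DMSO, 120 °C) would then give 31.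

**Step 18.** The most likely failure is consumption of material through reactions of the sulfonyl carbanion that the basic reagent generates (intramolecular attack on C11), or attack on the pivalate. The fallback sets out from 26 and comes back at 27. Cp2Zr(H)Cl would reduce the N-methoxy-N-methylamide to the aldehyde F9. A SmI2-mediated Barbier-type addition of 4-methoxybenzyl chloromethyl ether (non-basic) would give the secondary alcohol F10 as C11 epimers. DMP would oxidise it to 27.

**Step 6 (with consequences for step 15).** The most likely failure is over-reduction, or migration of the β,γ-alkene into conjugation during work-up, because the aldehyde α-protons are also allylic. The fallback sets out from 9 and comes back at 10. Excess i-Bu2AlH at 0 °C would give the stable homoallylic alcohol F11, which would be oxidised with DMP/NaHCO3 at 0 °C immediately before the aldol.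

## Further compounds

F1 | step 29 | allylic nitrite of 36 (C12–O–N=O) | C=C(CON=O)[C@@H]1C/C=C(/CO[Si](c2ccccc2)(c2ccccc2)C(C)(C)C)CC/C=C(/C2OCCO2)C[C@@H]1OC(=O)CC(C)C
F2 | step 29 | 6-(hydroxyimino) derivative of 36 (oxime geometry not defined) | C=C(CO)[C@@H]1C(=NO)/C=C(/CO[Si](c2ccccc2)(c2ccccc2)C(C)(C)C)CC/C=C(/C2OCCO2)C[C@@H]1OC(=O)CC(C)C
F3 | step 29 | 6-oxo derivative of 36 (4-en-6-one) | C=C(CO)[C@@H]1C(=O)/C=C(/CO[Si](c2ccccc2)(c2ccccc2)C(C)(C)C)CC/C=C(/C2OCCO2)C[C@@H]1OC(=O)CC(C)C
F4 | step 29 | (6R,7R,8S)-6,12-diol (6-OH cis to C11), C14 dioxolane, C15 tert-butyldiphenylsilyl ether | C=C(CO)[C@@H]1[C@H](O)/C=C(/CO[Si](c2ccccc2)(c2ccccc2)C(C)(C)C)CC/C=C(/C2OCCO2)C[C@@H]1OC(=O)CC(C)C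
F5 | step 29 | (6R,7S,8S)-12,6-olide with C14 as 1,3-dioxolan-2-yl and C15 tert-butyldiphenylsilyloxy | C=C1C(=O)O[C@@H]2/C=C(/CO[Si](c3ccccc3)(c3ccccc3)C(C)(C)C)CC/C=C(/C3OCCO3)C[C@H](OC(=O)CC(C)C)[C@H]12
F6 | step 22 | C3 methyl carbonate of 29 | C=C(COCc1ccc(OC)cc1)[C@@H]([C@@H](O[Si](CC)(CC)CC)C/C(=C\CS(=O)(=O)c1ccccc1)C1OCCO1)C/C=C(\COC(=O)OC)CO[Si](c1ccccc1)(c1ccccc1)C(C)(C)C
F7 | step 22 | C2 methoxycarbonyl derivative of F6 (α-sulfonyl ester, C2 epimers) | C=C(COCc1ccc(OC)cc1)[C@@H]([C@@H](O[Si](CC)(CC)CC)C/C(=C\C(C(=O)OC)S(=O)(=O)c1ccccc1)C1OCCO1)C/C=C(\COC(=O)OC)CO[Si](c1ccccc1)(c1ccccc1)C(C)(C)C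
F8 | step 22 | 2-methoxycarbonyl derivative of 31 (C2 epimers) | C=C(COCc2ccc(OC)cc2)[C@@H]1C/C=C(/CO[Si](c2ccccc2)(c2ccccc2)C(C)(C)C)CC(C(=O)OC)(S(=O)(=O)c2ccccc2)/C=C(/C2OCCO2)C[C@@H]1O[Si](CC)(CC)CC
F9 | step 18 | aldehyde corresponding to amide 26 (C11 formyl) | O=C[C@@H]([C@@H](O[Si](CC)(CC)CC)C/C(=C\CS(=O)(=O)c1ccccc1)C1OCCO1)C/C=C(\COC(=O)C(C)(C)C)CO[Si](c1ccccc1)(c1ccccc1)C(C)(C)C
F10 | step 18 | C11 secondary alcohol corresponding to ketone 27 (C11 epimers) | COc1ccc(COCC(O)[C@@H]([C@@H](O[Si](CC)(CC)CC)C/C(=C\CS(=O)(=O)c2ccccc2)C2OCCO2)C/C=C(\COC(=O)C(C)(C)C)CO[Si](c2ccccc2)(c2ccccc2)C(C)(C)C)cc1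
F11 | step 6 | (3E)-3-(1,3-dioxolan-2-yl)-5-(phenylsulfonyl)pent-3-en-1-ol | OCC/C(=C\CS(=O)(=O)c1ccccc1)C1OCCO1
A1 | alternative 1 | ten-membered C8 homoallylic alcohol (C6 and C12 tert-butyldimethylsilyl ethers, C14 4-methoxybenzyl ether, C15 tert-butyldiphenylsilyl ether) | C=C(CO[Si](C)(C)C(C)(C)C)[C@@H]1[C@H](O[Si](C)(C)C(C)(C)C)/C=C(/CO[Si](c2ccccc2)(c2ccccc2)C(C)(C)C)CC/C=C(/COCc2ccc(OC)cc2)C[C@@H]1O
A2 | alternative 2 | cyclodec-4-en-1(10)-yn-6-one with C8 triethylsilyloxy, C7 methoxycarbonylmethyl and C15 tert-butyldiphenylsilyloxy | O=C1/C=C(/CO[Si](c2ccccc2)(c2ccccc2)C(C)(C)C)CCC#CC[C@H](O[Si](CC)(CC)CC)[C@@H]1CC(=O)OC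
A3 | alternative 3 | ten-membered C15 methyl enoate (C6 and C12 tert-butyldimethylsilyl ethers, C8 triethylsilyl ether, C14 4-methoxybenzyl ether) | C=C(CO[Si](C)(C)C(C)(C)C)[C@@H]1[C@H](O[Si](C)(C)C(C)(C)C)/C=C(/C(=O)OC)CC/C=C(/COCc2ccc(OC)cc2)C[C@@H]1O[Si](CC)(CC)CC
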